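The retrosynthesis cuts two ring bonds of the benzophenone, C1-C2 in ring A and C1'-C2' in ring B (ketone-bearing carbon to phenol carbon). This unfolds both arenes at once into a linear C13 keto diester whose C7 is the diaryl ketone carbon.
This is possible because each ring is a C-methylated acylphloroglucinol. Oxygen sits on C2, C4 and C6, alternating with the acyl carbon C1, the methyl-bearing C3 and the unsubstituted C5. The single free hydroxyl (C2, C2') lies ortho to the ketone, where an ester carbonyl ends up after acyl substitution, and the C4 and C6 methoxy groups can travel as methyl enol ethers.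
The chain is cut further at C4-C5 and C9-C10 into two C4 dienolate units (methyl 2-methylacetoacetate as its enol ether) and a central C5 unit (dimethyl 3-hydroxyglutarate). The middle carbon stays a silyl-protected carbinol, so the ketone is released by a neutral oxidation and not by acid.
Forward: two-directional gamma-acylation joins the chain, orthoformate installs the second pair of enol ethers, and desilylation and oxidation give the keto diester. Base then closes ring A and ring B in one flask.
The target has no stereocentre. Only the alkene geometry of the open-chain compounds matters; it is set thermodynamically (all E) and is levelled anyway in the delocalised anions of the ring closure.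

Key step: step 8

Assumption: the open-chain enol ethers are drawn in their thermodynamically preferred all-E forms. Minor geometric or double-bond positional isomers would be carried along, because deprotonation in the ring-closing step leads to the same delocalised anion.

Step 1
Reactants: 1 methyl 2-methylacetoacetate; 2 trimethyl orthoformate
Product: 3 methyl (E)-3-methoxy-2-methylbut-2-enoate
Conditions: HC(OMe)3, H2SO4 (cat.), MeOH, rt; distillation
Reagents that add atoms: trimethyl orthoformate, COC(OC)OC
Why: Acid-catalysed methyl enol ether formation from a beta-keto ester with an orthoformate is routine, and under equilibrating conditions it should favour the E isomer, in which the ester is cis to the C4 methyl group.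

Step 2
Reactants: 4 dimethyl 3-hydroxypentanedioate
Product: 5 dimethyl 3-[(tert-butyldiphenylsilyl)oxy]pentanedioate
Conditions: TBDPSCl, imidazole, DMF, rt
Reagents that add atoms: tert-butyl(chloro)diphenylsilane, CC(C)(C)[Si](Cl)(c1ccccc1)c1ccccc1
Why: Imidazole-promoted silylation of a secondary alcohol is standard, and the TBDPS group is chosen because it withstands the acidic methanol of step 5 yet leaves with fluoride.

Step 3
Reactants: 5 dimethyl 3-[(tert-butyldiphenylsilyl)oxy]pentanedioate
Product: 6 3-[(tert-butyldiphenylsilyl)oxy]-N1,N5-dimethoxy-N1,N5-dimethylpentanediamide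
Conditions: MeNH(OMe)·HCl, iPrMgCl, THF, -20 → 0 °C
Reagents that add atoms: N,O-dimethylhydroxylamine hydrochloride, CNOC.Cl
Why: Direct aminolysis of esters by the chloromagnesium amide of N,O-dimethylhydroxylamine is well established for beta-silyloxy esters and should convert both termini into N-methoxy-N-methylamides.

Step 4
Reactants: 3 methyl (E)-3-methoxy-2-methylbut-2-enoate (2.6 equiv); 6 3-[(tert-butyldiphenylsilyl)oxy]-N1,N5-dimethoxy-N1,N5-dimethylpentanediamide
Product: 9 dimethyl (2E,11E)-7-[(tert-butyldiphenylsilyl)oxy]-3,11-dimethoxy-2,12-dimethyl-5,9-dioxotrideca-2,11-dienedioate, via lithium dienolate 7 (not isolated), via dilithium tetrahedral bis-adduct 8 (not isolated)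
Conditions: 3, LiN(iPr)2, THF, -78 °C; add 6, -78 → -40 °C; AcOH/THF, -78 °C
Reagents that add atoms: none
Why: In this vinylogous Claisen-type acylation the 1,3-dioxygenated dienolate 7 reacts at its gamma terminus (both oxygens push there and the alpha carbon is blocked by methyl), and the chelated adduct 8 of the Weinreb ketone synthesis survives until the cold acid quench, so neither over-addition nor enolate lactonisation to a pyrone should intervene.

Step 5
Reactants: 9 dimethyl (2E,11E)-7-[(tert-butyldiphenylsilyl)oxy]-3,11-dimethoxy-2,12-dimethyl-5,9-dioxotrideca-2,11-dienedioate; 2 trimethyl orthoformate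
Product: 10 dimethyl (2E,4E,9E,11E)-7-[(tert-butyldiphenylsilyl)oxy]-3,5,9,11-tetramethoxy-2,12-dimethyltrideca-2,4,9,11-tetraenedioate
Conditions: HC(OMe)3, TsOH (cat.), MeOH, rt → 45 °C; Et3N quench
Reagents that add atoms: trimethyl orthoformate, COC(OC)OC
Why: In this acid-catalysed orthoformate enol etherification of the two ketones the proton is lost from the doubly activated C4 and C10 methylenes, which places each new double bond in conjugation with its beta-methoxyacrylate, and equilibration should favour the E geometry known for beta-alkoxycrotonates.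

Step 6
Reactants: 10 dimethyl (2E,4E,9E,11E)-7-[(tert-butyldiphenylsilyl)oxy]-3,5,9,11-tetramethoxy-2,12-dimethyltrideca-2,4,9,11-tetraenedioate
Product: 11 dimethyl (2E,4E,9E,11E)-7-hydroxy-3,5,9,11-tetramethoxy-2,12-dimethyltrideca-2,4,9,11-tetraenedioate
Conditions: Bu4NF, AcOH, THF, rt
Reagents that add atoms: none
Why: Fluoride-induced desilylation is standard, and the acetic acid buffer keeps the liberated alkoxide from attacking the push-pull enol ethers or the esters.

Step 7
Reactants: 11 dimethyl (2E,4E,9E,11E)-7-hydroxy-3,5,9,11-tetramethoxy-2,12-dimethyltrideca-2,4,9,11-tetraenedioate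
Product: 12 dimethyl (2E,4E,9E,11E)-3,5,9,11-tetramethoxy-2,12-dimethyl-7-oxotrideca-2,4,9,11-tetraenedioate
Conditions: Dess-Martin periodinane, pyridine, CH2Cl2, 0 °C → rt; filtration through Et3N-deactivated silica, used at once
Reagents that add atoms: none
Why: The Dess-Martin oxidation of a secondary alcohol runs under buffered, non-aqueous conditions that enol ethers tolerate, so the central ketone appears without any acidic unmasking.

Step 8
Reactants: 12 dimethyl (2E,4E,9E,11E)-3,5,9,11-tetramethoxy-2,12-dimethyl-7-oxotrideca-2,4,9,11-tetraenedioate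
Product: 15 2,2'-dihydroxy-4,4',6,6'-tetramethoxy-3,3'-dimethylbenzophenone, via monocyclised potassium phenoxide 13 (not isolated), via dipotassium bis-phenoxide 14 (not isolated)
Conditions: KOtBu (6 equiv), THF, 0 → 60 °C; then 1 M HCl
Reagents that add atoms: none
Why: Proposed new method: KOtBu removes a proton from C6 and from C8 of 12, each flanked by the C7 ketone and a dienoate, and each delocalised anion attacks through C6 (C8) the terminal ester carbon C1 (C13) that the E,E geometry holds within reach; methoxide departs and the cyclohexadienone tautomerises to the ketone-chelated phenoxide, so 12 should pass irreversibly through 13 to 14, which HCl protonates to 15. The nearest precedents in type are the alkoxide-promoted intramolecular Claisen condensation of 3,5,7-trioxo esters, free or generated from 6-(2-oxoalkyl)-2-pyrones, to acylphloroglucinols, and the lactonisation of 5-oxido-3-methoxy-2,4-dienoates to 4-methoxy-2-pyrones, the oxygen counterpart, which shows that an ester conjugated with the attacking anion still undergoes six-membered acyl substitution. Ring A closes by 6-(enolexo)-exo-trig attack of C6 on C1 (aryl bond C1-C2) and ring B in the same mode by attack of C8 on C13 (aryl bond C1'-C2'), and no stereocentre is formed. Two selectivities are required, acyl substitution in preference to aldol-type closure and a free hydroxyl only at C2 and C2', and the substrate supplies both because C5 and C9 are no longer carbonyl groups, the four enol ether oxygens end as the C4, C6, C4' and C6' methoxy groups, and only the ester carbons become phenols. The other six-membered options are either reversible (attack of C2 on C7 creates a quaternary methyl-bearing carbon that cannot aromatise, and oxygen closures to a pyranylidene or a chromone are reopened by methoxide) or switched off by the excess of base, which keeps both arms anionic and so removes the cross-arm conjugate acceptors at C3/C11 and C5/C9, while the remote ester lies eight ring atoms away. Rotation about the weakened C2-C3 and C4-C5 bonds of the anion should let geometric and positional isomers of 12 reach the reactive conformer.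

Compound list
1 | methyl 2-methylacetoacetate | COC(=O)C(C)C(C)=O | starting material
2 | trimethyl orthoformate | COC(OC)OC | starting material
3 | methyl (E)-3-methoxy-2-methylbut-2-enoate | COC(=O)/C(C)=C(OC)\C | intermediate
4 | dimethyl 3-hydroxypentanedioate | COC(=O)CC(O)CC(=O)OC | starting material
5 | dimethyl 3-[(tert-butyldiphenylsilyl)oxy]pentanedioate | COC(=O)CC(CC(=O)OC)O[Si](c1ccccc1)(c1ccccc1)C(C)(C)C | intermediate
6 | 3-[(tert-butyldiphenylsilyl)oxy]-N1,N5-dimethoxy-N1,N5-dimethylpentanediamide | CON(C)C(=O)CC(CC(=O)N(C)OC)O[Si](c1ccccc1)(c1ccccc1)C(C)(C)C | intermediate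
7 | lithium 1,3-dimethoxy-2-methylbuta-1,3-dien-1-olate (not isolated) | [Li+].[O-]C(OC)=C(C)C(=C)OC | intermediate
8 | dilithium bis(alkoxide) from twofold addition of 7 to the amide carbonyls of 6 (not isolated) | [Li+].[Li+].COC(=O)/C(C)=C(OC)\CC([O-])(N(C)OC)CC(O[Si](c1ccccc1)(c1ccccc1)C(C)(C)C)CC([O-])(N(C)OC)C\C(OC)=C(C)/C(=O)OC | intermediate
9 | dimethyl (2E,11E)-7-[(tert-butyldiphenylsilyl)oxy]-3,11-dimethoxy-2,12-dimethyl-5,9-dioxotrideca-2,11-dienedioate | COC(=O)/C(C)=C(OC)\CC(=O)CC(O[Si](c1ccccc1)(c1ccccc1)C(C)(C)C)CC(=O)C\C(OC)=C(C)/C(=O)OC | intermediate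
10 | dimethyl (2E,4E,9E,11E)-7-[(tert-butyldiphenylsilyl)oxy]-3,5,9,11-tetramethoxy-2,12-dimethyltrideca-2,4,9,11-tetraenedioate | COC(=O)/C(C)=C(OC)\C=C(OC)/CC(O[Si](c1ccccc1)(c1ccccc1)C(C)(C)C)C/C(OC)=C\C(OC)=C(C)/C(=O)OC | intermediate
11 | dimethyl (2E,4E,9E,11E)-7-hydroxy-3,5,9,11-tetramethoxy-2,12-dimethyltrideca-2,4,9,11-tetraenedioate | COC(=O)/C(C)=C(OC)\C=C(OC)/CC(O)C/C(OC)=C\C(OC)=C(C)/C(=O)OC | intermediate
12 | dimethyl (2E,4E,9E,11E)-3,5,9,11-tetramethoxy-2,12-dimethyl-7-oxotrideca-2,4,9,11-tetraenedioate | COC(=O)/C(C)=C(OC)\C=C(OC)/CC(=O)C/C(OC)=C\C(OC)=C(C)/C(=O)OC | intermediate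
13 | potassium phenoxide of methyl (2E,4E)-7-(2-hydroxy-4,6-dimethoxy-3-methylphenyl)-3,5-dimethoxy-2-methyl-7-oxohepta-2,4-dienoate (not isolated) | [K+].COC(=O)/C(C)=C(OC)\C=C(OC)/CC(=O)c1c(OC)cc(OC)c(C)c1[O-] | intermediate
14 | dipotassium bis-phenoxide of 2,2'-dihydroxy-4,4',6,6'-tetramethoxy-3,3'-dimethylbenzophenone (not isolated) | [K+].[K+].COc1cc(OC)c(C(=O)c2c(OC)cc(OC)c(C)c2[O-])c([O-])c1C | intermediate
15 | 2,2'-dihydroxy-4,4',6,6'-tetramethoxy-3,3'-dimethylbenzophenone | COc1cc(OC)c(C(=O)c2c(OC)cc(OC)c(C)c2O)c(O)c1C | target

Total step count: 8. Longest linear sequence: 7 steps (4 → 5 → 6 → 9 → 10 → 11 → 12 → 15). Step 1 lies on the side branch.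

Steps most likely to fail

Step 8.
- **What may go wrong:** The ester is the far end of the same conjugated anion that has to attack it, so acyl substitution may be too slow. Material may then drain into cross-arm conjugate addition-elimination, or into oxygen closure at the monocyclised stage.
- **Fallback:** It uses the known pyrone-masked Claisen folding, sets out from 9 and returns at 15.
 - DBU in refluxing toluene lactonises both 5-oxo-enoate arms to 6,6'-{2-[(tert-butyldiphenylsilyl)oxy]propane-1,3-diyl}bis(4-methoxy-3-methyl-2H-pyran-2-one) F1.
 - Bu4NF/AcOH then frees 6,6'-(2-hydroxypropane-1,3-diyl)bis(4-methoxy-3-methyl-2H-pyran-2-one) F2.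
 - Dess-Martin periodinane oxidises it to 1,3-bis(4-methoxy-3-methyl-2-oxo-2H-pyran-6-yl)propan-2-one F3.
 - Mg(OMe)2 in refluxing MeOH opens both lactones. The resulting 3-methoxy-5,7-dioxo esters, whose nucleophilic carbon now lies between two true ketones, undergo Claisen cyclisation to 2,2',6,6'-tetrahydroxy-4,4'-dimethoxy-3,3'-dimethylbenzophenone F4.
 - Me2SO4 (two equivalents) with K2CO3 in acetone should methylate, in each ring, the less hindered hydroxyl at C6/C6'. The methyl-flanked C2/C2' hydroxyl stays chelated to the ketone and unreactive, which gives 15.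

Step 5.
- **What may go wrong:** The enol may lactonise onto the cis ester. A cross-arm aldol-type closure may occur within the 1,5-diketone. Acid may induce loss of the silyloxy group, or the enol ether may form away from conjugation.
- **Fallback:** It replaces acid-catalysed equilibration by kinetic enolate trapping, sets out from 9 and returns at 10. KN(SiMe3)2 (slightly more than two equivalents) in THF-DMPU at -78 °C converts both ketones at once into their extended potassium enolates, so no ketone remains as an aldol acceptor. Methyl triflate, a hard alkylating agent, should then trap them on oxygen in the absence of any acid. No new compound lies on this path.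

Step 4.
- **What may go wrong:** The basic dienolate may deprotonate the amide alpha-methylene, which would be followed by beta-elimination of the silyloxy group. Attack may also occur through the alpha carbon of the dienolate.
- **Fallback:** It moves the C4-C5 and C9-C10 bond formation to a Lewis-acid-mediated vinylogous Mukaiyama aldol reaction, sets out from 6 and 3, and returns at 9.
 - DIBAL-H at -78 °C reduces 6 to 3-[(tert-butyldiphenylsilyl)oxy]pentanedial F5.
 - Separately, 3 is converted with LiN(iPr)2 and Me3SiCl into [(1,3-dimethoxy-2-methylbuta-1,3-dien-1-yl)oxy]trimethylsilane F6.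
 - BF3·OEt2 in CH2Cl2 at -78 °C joins two molecules of the diene through their gamma termini to the dialdehyde. The product is dimethyl (2E,11E)-7-[(tert-butyldiphenylsilyl)oxy]-5,9-dihydroxy-3,11-dimethoxy-2,12-dimethyltrideca-2,11-dienedioate F7, a diastereomer mixture whose carbinol centres are of no consequence.
 - Dess-Martin periodinane oxidises both carbinols to give 9.

Further compounds
F1 | step 8 | 6,6'-{2-[(tert-butyldiphenylsilyl)oxy]propane-1,3-diyl}bis(4-methoxy-3-methyl-2H-pyran-2-one) | COc1cc(CC(Cc2cc(OC)c(C)c(=O)o2)O[Si](c2ccccc2)(c2ccccc2)C(C)(C)C)oc(=O)c1C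
F2 | step 8 | 6,6'-(2-hydroxypropane-1,3-diyl)bis(4-methoxy-3-methyl-2H-pyran-2-one) | COc1cc(CC(O)Cc2cc(OC)c(C)c(=O)o2)oc(=O)c1C
F3 | step 8 | 1,3-bis(4-methoxy-3-methyl-2-oxo-2H-pyran-6-yl)propan-2-one | COc1cc(CC(=O)Cc2cc(OC)c(C)c(=O)o2)oc(=O)c1C
F4 | step 8 | 2,2',6,6'-tetrahydroxy-4,4'-dimethoxy-3,3'-dimethylbenzophenone | COc1cc(O)c(C(=O)c2c(O)cc(OC)c(C)c2O)c(O)c1C
F0 | step 5 | none | none
F5 | step 4 | 3-[(tert-butyldiphenylsilyl)oxy]pentanedial | O=CCC(CC=O)O[Si](c1ccccc1)(c1ccccc1)C(C)(C)C
F6 | step 4 | [(1,3-dimethoxy-2-methylbuta-1,3-dien-1-yl)oxy]trimethylsilane | COC(=C)C(C)=C(OC)O[Si](C)(C)C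
F7 | step 4 | dimethyl (2E,11E)-7-[(tert-butyldiphenylsilyl)oxy]-5,9-dihydroxy-3,11-dimethoxy-2,12-dimethyltrideca-2,11-dienedioate | COC(=O)/C(C)=C(OC)\CC(O)CC(O[Si](c1ccccc1)(c1ccccc1)C(C)(C)C)CC(O)C\C(OC)=C(C)/C(=O)OC
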